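**Strategy.** Everything rests on cutting the bond between the CH2 of the cyclohexane-1,2-dione (ring C) and the ring-fusion CH of the γ-lactone (ring B). That CH2 is γ to the ketone beside the quaternary carbon and the CH is β to the lactone carbonyl, so the pair is a vinylogous Michael retron. The precursor is a 14-membered β-keto macrolactone carrying a tertiary aldehyde and an α-methoxy-β-methyl enone. One base-mediated operation stitches it across: transannular Knoevenagel condensation closes ring B, vinylogous Michael (6π) closure forms ring C and the 11-membered ring D, and methylation of the resulting enolate sets the quaternary centre.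

Key step: step 18

Remark (labels): ring A = cyclohexene, B = γ-lactone, C = cyclohexane-1,2-dione, D = 11-membered carbocycle; Cs = spiro carbon, Ca = quaternary lactone α-carbon, Cb = lactone β-CH, K1 and K2 = ketone carbons (K1 on Ca), Cm = ring C methine, Ch = ring C CH2.
Remark (ligand): the enantiomer of t-Bu-PHOX that selects the anhydride carbonyl leading to the (2S,4R) keto acid of step 1 is fixed in a first screen.
Remark (alkene geometry): the metathesis of step 16 is assumed to favour the E alkene, which is drawn; the geometry is erased in step 17.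
Remark (tautomer): the 1,2-diketone drawn for the target is taken as the resting tautomer of the diosphenol/diketone pair in the bridged ring C.
Remark (supply): meso-2,4-dimethylglutaric anhydride, methyl 2-(dimethoxyphosphoryl)-2-methoxyacetate, tert-butyl but-2-ynoate and pent-1-en-4-yne are taken as commercial.

**Fragment 1: acylketene precursor**

Step 1
Reactants: 1 meso-2,4-dimethylglutaric anhydride
Product: 2 (2S,4R)-2,4-dimethyl-5-oxohexanoic acid
Conditions: Me2Zn, [Rh(cod)Cl]2 (cat.), t-Bu-PHOX (cat., enantiomer that gives the (2S,4R) acid), THF, 50 °C; then 1 M HCl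
Reagents that add atoms: dimethylzinc, C[Zn]C
Why: Rhodium-catalysed enantioselective alkylative desymmetrisation of a meso anhydride with an organozinc, in which the chiral P,N-ligand lets monovalent rhodium insert into one enantiotopic acyl–O bond, so the syn-1,3-dimethyl pair of 1 is kept and becomes non-racemic.

Step 2
Reactants: 2 (2S,4R)-2,4-dimethyl-5-oxohexanoic acid
Product: 3 S-ethyl (2S,4R)-2,4-dimethyl-5-oxohexanethioate
Conditions: EtSH, DCC, DMAP (cat.), CH2Cl2, 0 → 23 °C
Reagents that add atoms: ethanethiol, CCS
Why: Steglich-type carbodiimide thioesterification activates only the acid, leaves the ketone alone and should not disturb the α-stereocentre while DMAP stays catalytic.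

Step 3
Reactants: 3 S-ethyl (2S,4R)-2,4-dimethyl-5-oxohexanethioate
Product: 4 (2S,4R)-2,4-dimethyl-5-oxohexanal
Conditions: Et3SiH, Pd/C (cat.), acetone, 23 °C
Reagents that add atoms: none
Why: Fukuyama reduction, in which zerovalent palladium inserts into the C–S bond and the silane delivers hydride, stops at the aldehyde and does not touch the ketone.

Step 4
Reactants: 4 (2S,4R)-2,4-dimethyl-5-oxohexanal
Product: 5 (3R,5S)-3,5-dimethylhept-6-en-2-one
Conditions: Ph3PCH3Br, KN(SiMe3)2, THF, 0 °C; then 4 (1 equiv), −78 → 0 °C
Reagents that add atoms: methyltriphenylphosphonium bromide, C[P+](c1ccccc1)(c1ccccc1)c1ccccc1.[Br-]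
Why: Wittig methylenation with one equivalent of ylide at low temperature is chemoselective for the aldehyde over the α-branched ketone and fast enough to outrun aldol closure and epimerisation.

Step 5
Reactants: 5 (3R,5S)-3,5-dimethylhept-6-en-2-one; 6 methyl 2-(dimethoxyphosphoryl)-2-methoxyacetate
Product: 7 methyl (2Z,4R,6S)-2-methoxy-3,4,6-trimethylocta-2,7-dienoate
Conditions: 6, NaH, THF, 0 °C; then 5, 0 → 65 °C
Reagents that add atoms: none
Why: Horner–Wadsworth–Emmons olefination of a methyl ketone with an α-alkoxyphosphonate should place the larger branched chain trans to the ester, so that the vinylic CH3 (future Ch) lies cis to the carbonyl.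

Step 6
Reactants: 7 methyl (2Z,4R,6S)-2-methoxy-3,4,6-trimethylocta-2,7-dienoate; 8 tert-butyl acetate
Product: 9 tert-butyl (4Z,6R,8S)-4-methoxy-5,6,8-trimethyl-3-oxodeca-4,9-dienoate
Conditions: 8 (3 equiv), LiN(i-Pr)2, THF, −78 °C; then 7, −78 → 0 °C; AcOH
Reagents that add atoms: none
Why: Crossed Claisen condensation works because 7 has no α-hydrogen and a hindered β-carbon, so the excess ester enolate can only acylate, and the product is stored as its enolate until the quench.

**Fragment 2: chiral dienophile**

Step 7
Reactants: 10 (S)-lactic acid; 11 pivalaldehyde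
Product: 12 (2S,5S)-2-tert-butyl-5-methyl-1,3-dioxolan-4-one
Conditions: TsOH (cat.), pentane, reflux, azeotropic removal of water; recrystallisation
Reagents that add atoms: none
Why: Acid-catalysed acetalisation under equilibrating conditions favours the cis-dioxolanone, so the lactic acid stereocentre is copied onto the acetal carbon.

Step 8
Reactants: 12 (2S,5S)-2-tert-butyl-5-methyl-1,3-dioxolan-4-one
Product: 13 (2R)-5-bromo-2-tert-butyl-5-methyl-1,3-dioxolan-4-one
Conditions: NBS, AIBN (cat.), PhCF3, reflux
Reagents that add atoms: N-bromosuccinimide, O=C1CCC(=O)N1Br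
Why: Wohl–Ziegler radical bromination selects the captodative tertiary C5–H, and the configuration at C5 is irrelevant because it is lost in the next step.

Step 9
Reactants: 13 (2R)-5-bromo-2-tert-butyl-5-methyl-1,3-dioxolan-4-one
Product: 14 (S)-2-tert-butyl-5-methylidene-1,3-dioxolan-4-one
Conditions: Et3N, Et2O, 0 → 23 °C
Reagents that add atoms: none
Why: E2 dehydrobromination can only occur toward the methyl group and leaves the acetal stereocentre as the sole stereocontrol element.

**Fragment 3: diene and ring A**

Step 10
Reactants: 15 tert-butyl but-2-ynoate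
Product: 16 tert-butyl (E)-2-(tributylstannyl)but-2-enoate
Conditions: Bu3SnH, Pd(PPh3)4 (cat.), THF, 0 → 23 °C
Reagents that add atoms: tributyltin hydride, CCCC[SnH](CCCC)CCCC
Why: Palladium-catalysed hydrostannation of an ynoate is a syn addition with tin α to the ester, which puts the CH3 trans to tin as the diene needs.

Step 11
Reactants: 17 pent-1-en-4-yne
Product: 19 (E)-1-iodopenta-1,4-diene, via alkenylzirconocene chloride 18 (not isolated)
Conditions: Cp2Zr(H)Cl (1.0 equiv), CH2Cl2, 0 → 23 °C; then I2, 0 °C
Reagents that add atoms: iodine, II
Why: Hydrozirconation–iodinolysis adds syn with zirconium at the terminus, takes the alkyne faster than the terminal alkene, and iodine replaces zirconium with retention.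

Step 12
Reactants: 16 tert-butyl (E)-2-(tributylstannyl)but-2-enoate; 19 (E)-1-iodopenta-1,4-diene
Product: 20 tert-butyl (2Z,3E)-2-ethylidenehepta-3,6-dienoate
Conditions: Pd2(dba)3 (cat.), AsPh3, CuI (cat.), NMP, 23 → 40 °C
Reagents that add atoms: none
Why: Stille coupling at zerovalent palladium proceeds with retention at both alkenyl partners and so gives the diene with both terminal substituents pointing outward.

Step 13
Reactants: 20 tert-butyl (2Z,3E)-2-ethylidenehepta-3,6-dienoate; 14 (S)-2-tert-butyl-5-methylidene-1,3-dioxolan-4-one
Product: 21 spiro-dioxolanone cycloadduct (ring A with allyl, CH3 and spiro O all cis; tert-butyl trans to the allyl-bearing carbon)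
Conditions: 14 (2 equiv), BHT, toluene, 110 °C, sealed tube
Reagents that add atoms: none
Why: Thermal Diels–Alder reaction of a 2-alkoxycarbonyl diene with a captodative methylene-dioxolanone, in which the para orientation puts Cs next to the allyl-bearing carbon, the carbonyl-exo transition state typical of this dienophile makes spiro O, allyl and CH3 all cis, and approach anti to the tert-butyl group fixes the absolute sense of the three new stereocentres.

Step 14
Reactants: 21 spiro-dioxolanone cycloadduct
Product: 23 tert-butyl (3S,4R,6S)-4-formyl-4-hydroxy-6-methyl-3-(prop-2-enyl)cyclohex-1-ene-1-carboxylate, via dioxolane lactol 22 (not isolated)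
Conditions: i-Bu2AlH (1.1 equiv), CH2Cl2, −78 °C; aq. potassium sodium tartrate; SiO2, wet CH2Cl2, then vacuum
Reagents that add atoms: none
Why: Partial i-Bu2AlH reduction takes the acylal-type lactone carbonyl in preference to the conjugated tert-butyl ester, and the lactol collapses with loss of volatile pivalaldehyde without touching the fully substituted Cs.

**Union, macrocycle and endgame**

Step 15
Reactants: 23 ring A α-hydroxy aldehyde; 9 tert-butyl β-keto ester
Product: 25 β-keto ester of the tertiary alcohol of 23 (aldehyde free, two terminal alkenes), via acylketene 24 (not isolated)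
Conditions: 9 (1.5 equiv), toluene, 110 °C, slow distillation of t-BuOH
Reagents that add atoms: none
Why: tert-Butyl β-keto esters lose t-BuOH on heating to give acylketenes that acylate even tertiary alcohols without catalyst (transacetoacetylation type), and the neutral medium should leave the aldehyde and the active methylene unreacted.

Step 16
Reactants: 25 acyclic β-keto ester aldehyde
Product: 26 14-membered unsaturated β-keto macrolactone (E alkene drawn)
Conditions: second-generation Grubbs catalyst RuCl2(=CHPh)(PCy3)(SIMes) (10 mol %), CH2Cl2 (1 mM), 40 °C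
Reagents that add atoms: none
Why: Ring-closing metathesis engages only the two monosubstituted alkenes, the tri- and tetrasubstituted electron-poor alkenes being inert, and a flexible 14-membered lactone is a favourable ring size at high dilution.

Step 17
Reactants: 26 unsaturated macrolactone
Product: 27 saturated 14-membered β-keto macrolactone with tertiary aldehyde and α-methoxy-β-methyl enone
Conditions: H2 (1 atm), Pd/C, EtOAc, 23 °C, stopped after one equivalent
Reagents that add atoms: none
Why: Heterogeneous hydrogenation discriminates by substitution, so the 1,2-disubstituted ring alkene is saturated while the trisubstituted enoate, the tetrasubstituted enol ether and the hindered aldehyde remain.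

Step 18
Reactants: 27 saturated β-keto macrolactone
Product: 30 tetracyclic α-methoxy enone tert-butyl ester (rings A–D complete, Ca methylated), via macrocyclic 3-acylbutenolide 28 (not isolated), via caesium enolate 29 (not isolated)
Conditions: Cs2CO3, 4 Å MS, DMF (5 mM), 23 → 45 °C; then MeI, 0 → 23 °C
Reagents that add atoms: iodomethane, CI
Why: Cs2CO3 converts the β-keto ester CH2 (future Ca) into its enolate, which adds to the adjacent tertiary aldehyde (future Cb) and loses water, a transannular Knoevenagel condensation that closes ring B in the 5-exo-trig mode and gives 3-acylbutenolide 28, whose Cb is activated by both K1 and the lactone carbonyl. Reversible γ-deprotonation of the vinylic CH3 (future Ch) of the α-methoxy enone then gives a 3-oxidohexatriene, Cb=Ca–K1(O−)=K2(OMe)–Cm=Ch, that forms the Ch–Cb bond and thereby closes ring C in the 6-endo-trig mode and ring D at the same time; the closest known reaction types are the intramolecular vinylogous Michael addition and the disrotatory 6π electrocyclisation of 2-acceptor-3-donor hexatrienes. The closure is irreversible because it ends in the stabilised β-keto lactone enolate 29, which MeI alkylates on carbon (β-dicarbonyl alkylation). Cb is controlled by the macrocycle, since the six-atom tether runs from Cm to the ring A carbon that stands on the upper face of the butenolide, so Ch should reach Cb from that face, the lower one being screened by the ring A CH2. Ca is controlled by the ring fusion, because MeI can approach only the convex face syn to the new Cb–H and opposite to the bridging chain, which gives the cis-fused B/C system. The step needs CH3 over CH deprotonation and C- over O-methylation: A1,3 strain against the methoxy group holds the allylic methine C–H in the alkene plane and keeps it non-acidic so that its stereocentre survives, deprotonation at a wrong site or with a wrong enolate geometry is reversible under the weak base, and soft MeI in DMF favours carbon.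

Step 19
Reactants: 30 tetracyclic α-methoxy enone tert-butyl ester
Product: 32 target CNP0115928.1, via diosphenol acid 31 (not isolated)
Conditions: BCl3, CH2Cl2, −78 → 0 °C; H2O; SiO2
Reagents that add atoms: none
Why: Chelation of BCl3 between K1=O and the enol ether oxygen triggers chloride SN2 demethylation while the tert-butyl ester ionises (Lewis acid dealkylation), and the freed diosphenol ketonises by protonation of Cm from the convex face, which is also the thermodynamic outcome because only the cis-1,3 bridge fits ring D.

**Compound list**

1 | meso-2,4-dimethylglutaric anhydride | C[C@H]1C[C@@H](C)C(=O)OC1=O | starting material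
2 | (2S,4R)-2,4-dimethyl-5-oxohexanoic acid | CC(=O)[C@H](C)C[C@H](C)C(=O)O | intermediate
3 | S-ethyl (2S,4R)-2,4-dimethyl-5-oxohexanethioate | CC(=O)[C@H](C)C[C@H](C)C(=O)SCC | intermediate
4 | (2S,4R)-2,4-dimethyl-5-oxohexanal | CC(=O)[C@H](C)C[C@H](C)C=O | intermediate
5 | (3R,5S)-3,5-dimethylhept-6-en-2-one | CC(=O)[C@H](C)C[C@H](C)C=C | intermediate
6 | methyl 2-(dimethoxyphosphoryl)-2-methoxyacetate | COC(=O)C(OC)P(=O)(OC)OC | starting material
7 | methyl (2Z,4R,6S)-2-methoxy-3,4,6-trimethylocta-2,7-dienoate | COC(=O)/C(OC)=C(\C)[C@H](C)C[C@H](C)C=C | intermediate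
8 | tert-butyl acetate | CC(=O)OC(C)(C)C | starting material
9 | tert-butyl (4Z,6R,8S)-4-methoxy-5,6,8-trimethyl-3-oxodeca-4,9-dienoate | CC(C)(C)OC(=O)CC(=O)/C(OC)=C(\C)[C@H](C)C[C@H](C)C=C | intermediate
10 | (S)-lactic acid | C[C@H](O)C(=O)O | starting material
11 | pivalaldehyde | CC(C)(C)C=O | starting material
12 | (2S,5S)-2-tert-butyl-5-methyl-1,3-dioxolan-4-one | C[C@@H]1O[C@H](C(C)(C)C)OC1=O | intermediate
13 | (2R)-5-bromo-2-tert-butyl-5-methyl-1,3-dioxolan-4-one | CC1(Br)O[C@H](C(C)(C)C)OC1=O | intermediate
14 | (S)-2-tert-butyl-5-methylidene-1,3-dioxolan-4-one | C=C1O[C@H](C(C)(C)C)OC1=O | intermediate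
15 | tert-butyl but-2-ynoate | CC#CC(=O)OC(C)(C)C | starting material
16 | tert-butyl (E)-2-(tributylstannyl)but-2-enoate | C/C=C(/[Sn](CCCC)(CCCC)CCCC)C(=O)OC(C)(C)C | intermediate
17 | pent-1-en-4-yne | C=CCC#C | starting material
18 | (E)-penta-1,4-dienylzirconocene chloride (cyclopentadienyl rings drawn σ-bonded) | C=CC/C=C/[Zr](Cl)(C1C=CC=C1)C1C=CC=C1 | intermediate
19 | (E)-1-iodopenta-1,4-diene | C=CC/C=C/I | intermediate
20 | tert-butyl (2Z,3E)-2-ethylidenehepta-3,6-dienoate | C/C=C(/C=C/CC=C)C(=O)OC(C)(C)C | intermediate
21 | spiro-dioxolanone cycloadduct | C=CC[C@H]1C=C(C(=O)OC(C)(C)C)[C@@H](C)C[C@@]12O[C@H](C(C)(C)C)OC2=O | intermediate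
22 | dioxolane lactol of 21 (anomeric centre undefined) | C=CC[C@H]1C=C(C(=O)OC(C)(C)C)[C@@H](C)C[C@@]12O[C@H](C(C)(C)C)OC2O | intermediate
23 | tert-butyl (3S,4R,6S)-4-formyl-4-hydroxy-6-methyl-3-(prop-2-enyl)cyclohex-1-ene-1-carboxylate | C=CC[C@H]1C=C(C(=O)OC(C)(C)C)[C@@H](C)C[C@]1(O)C=O | intermediate
24 | acylketene from 9 | O=C=CC(=O)/C(OC)=C(\C)[C@H](C)C[C@H](C)C=C | intermediate
25 | acyclic β-keto ester aldehyde | C=CC[C@H]1C=C(C(=O)OC(C)(C)C)[C@@H](C)C[C@@]1(C=O)OC(=O)CC(=O)/C(OC)=C(\C)[C@H](C)C[C@H](C)C=C | intermediate
26 | unsaturated 14-membered β-keto macrolactone (E) | C[C@@H]1/C=C/C[C@H]2C=C(C(=O)OC(C)(C)C)[C@@H](C)C[C@@]2(C=O)OC(=O)CC(=O)/C(OC)=C(\C)[C@H](C)C1 | intermediate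
27 | saturated 14-membered β-keto macrolactone | C[C@@H]1CCC[C@H]2C=C(C(=O)OC(C)(C)C)[C@@H](C)C[C@@]2(C=O)OC(=O)CC(=O)/C(OC)=C(\C)[C@H](C)C1 | intermediate
28 | macrocyclic 3-acylbutenolide (13-membered carbocycle, ring B closed) | C[C@@H]1CCC[C@H]2C=C(C(=O)OC(C)(C)C)[C@@H](C)C[C@@]23OC(=O)C(=C3)C(=O)/C(OC)=C(\C)[C@H](C)C1 | intermediate
29 | caesium enolate of the tetracyclic β-keto lactone | C[C@@H]1CCC[C@H]2C=C(C(=O)OC(C)(C)C)[C@@H](C)C[C@@]23OC(=O)C2=C([O-])C(OC)=C(C[C@H]23)[C@H](C)C1.[Cs+] | intermediate
30 | tetracyclic α-methoxy enone tert-butyl ester | C[C@@H]1CCC[C@H]2C=C(C(=O)OC(C)(C)C)[C@@H](C)C[C@@]23OC(=O)[C@@]2(C)C(=O)C(OC)=C(C[C@H]23)[C@H](C)C1 | intermediate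
31 | diosphenol acid (enol tautomer of the target) | C[C@@H]1CCC[C@H]2C=C(C(=O)O)[C@@H](C)C[C@@]23OC(=O)[C@@]2(C)C(=O)C(O)=C(C[C@H]23)[C@H](C)C1 | intermediate
32 | CNP0115928.1 | C[C@@H]1CCC[C@H]2C=C(C(=O)O)[C@@H](C)C[C@@]23OC(=O)[C@@]2(C)C(=O)C(=O)[C@H](C[C@H]23)[C@H](C)C1 | target

**Step count.** Total steps: 19. Longest linear sequence: 11 steps (steps 1–6 and 15–19).

**Steps most likely to fail**

Step 18. The closure may take the lower face of the butenolide. Competing γ-deprotonation may scramble the allylic methine. The acylbutenolide may oligomerise by intermolecular Michael addition, or the enolate may methylate on oxygen. The fallback replaces the anionic cascade with a stepwise, neutral pericyclic route that sets out from 27. Piperidinium acetate in toluene should stop at the isolable 28. Soft enolisation with TBSOTf and Et3N should give the macrocyclic 3-silyloxyhexatriene F1. Heating in toluene should close the same bond by thermal 6π electrocyclisation to the tetracyclic silyl dienol ether F2. CsF and MeI in DMF then unmask and methylate the enolate, and the route is rejoined at 30.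

Step 5. Addition to the hindered, enolisable ketone may be slow, so that enolisation, epimerisation next to the carbonyl and poor control of alkene geometry compete. The fallback sets out from 5 and builds the alkene by aldol addition and elimination. The lithium enolate of methyl methoxyacetate (LiN(i-Pr)2, THF, −78 °C) should add to give the β-hydroxy-α-methoxy ester F3. MsCl and Et3N convert it into the tertiary mesylate F4. DBU then eliminates by the E1cB path toward the ester α-carbon, and the route is rejoined at 7.

Step 16. Oligomerisation, sequestration of ruthenium by the chelating β-keto ester and sluggish reaction at the branched vinyl group may defeat ring closure. The fallback changes the ring-closing bond and sets out from 23 and 9. Cross metathesis with the second-generation Hoveyda–Grubbs catalyst RuCl2(=CH-2-(i-PrO)C6H4)(SIMes) joins the two terminal alkenes first, giving the seco hydroxy aldehyde β-keto ester F5. Thermolysis in toluene at high dilution then lets the tertiary alcohol trap the acylketene intramolecularly (macrolactonisation), and the route is rejoined at 26.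

**Further compounds**

F1 | step 18 | macrocyclic 3-silyloxyhexatriene | C[C@@H]1CCC[C@H]2C=C(C(=O)OC(C)(C)C)[C@@H](C)C[C@@]23OC(=O)C(=C3)/C(O[Si](C)(C)C(C)(C)C)=C(/OC)C(=C)[C@H](C)C1
F2 | step 18 | tetracyclic silyl dienol ether | C[C@@H]1CCC[C@H]2C=C(C(=O)OC(C)(C)C)[C@@H](C)C[C@@]23OC(=O)C2=C(O[Si](C)(C)C(C)(C)C)C(OC)=C(C[C@H]23)[C@H](C)C1
F3 | step 5 | β-hydroxy-α-methoxy ester (two new centres undefined) | COC(=O)C(OC)C(C)(O)[C@H](C)C[C@H](C)C=C
F4 | step 5 | tertiary mesylate | COC(=O)C(OC)C(C)(OS(C)(=O)=O)[C@H](C)C[C@H](C)C=C
F5 | step 16 | seco hydroxy aldehyde β-keto ester | CC(C)(C)OC(=O)CC(=O)/C(OC)=C(\C)[C@H](C)C[C@H](C)/C=C/C[C@H]1C=C(C(=O)OC(C)(C)C)[C@@H](C)C[C@]1(O)C=O
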